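## Structural features

Kanzonol T is an achiral isoflavone: a benzopyran-4-one (rings A and C) whose C3 is joined by a single C3–C1' bond to ring B, and ring B is fused along C3'–C4' to a 2,2-dimethyl-2H-pyran (ring D), so the C3 substituent is a 5-hydroxy-2,2-dimethylchromen-6-yl group with its free hydroxyl (on C2') next to the inter-ring bond. Ring A has the phloroglucinol pattern: the 5-OH (hydrogen-bonded to the C4 carbonyl) and the 7-OH flank C6, which carries a 3-hydroxy-3-methylbutyl chain ending in a tertiary alcohol. There is no stereocentre, so none stand next to each other; the only stereochemical element on the way is the geometry of the enol double bond that becomes C2=C3. The fragile groups are the chromene double bond of ring D (strong acid, electrophiles, oxidants, hydrogenation, ultraviolet light), the tertiary alcohol (ionisation in strong acid, then closure onto the 5- or 7-oxygen or loss of water) and the electron-rich free polyphenol. The real difficulty is regiochemical: the chain must be on C6 and not C8, ring D must be fused in the angular sense with the 2'-hydroxyl free, and ring C must be closed without harming ring D. The key step exploits the fact that O1 (on C8a) and the carbonyl carbon C4 (on C4a) sit on adjacent carbons of ring A with the C5 oxygen next to C4a. This is the pattern left when a 3-alkoxyaryne takes up an oxygen nucleophile at its remote carbon and an acyl group at its near carbon. Before ring C is attached, ring A is also mirror-symmetric about the C6···C8a axis, so a symmetric 4-alkyl-3,5-dioxygenated phenol fixes the chain on C6 with no selectivity problem.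

## Logic of the disconnections

**23 to 22.** The four O–CH2OMe acetal bonds (on the 5-, 7- and 2'-oxygens and on the side-chain oxygen) are cut last. Free hydroxyls would quench the organolithium steps, add to the aryne or protonate the aryl anion of the key step. One acetal type on all four oxygens means one closing operation. The demand is an acid mild enough for ring D and for the tertiary alcohol.

**22 to 12 and 18.** O1–C8a and C4–C4a are cut. Both lie on neighbouring ring A carbons, so one aryne can form them in one operation. The cut removes ring C and divides the molecule into two halves of similar size. The forward step must add oxygen at C8a and not C4a, arylate oxygen and not carbon, hold the new aryl ether cis to the ester, and exclude proton donors.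

**12 to 9 to 8.** In 12 the C–Si bond and the O–S bond are cut. Silicon is placed ortho to oxygen by a 1,3 shift from oxygen to the carbon that carried bromine (through 10 and 11), so its position is not in doubt. In 9 the C–Br bond is cut. The two ortho positions of 8 are equivalent and the para position is blocked, so only one monobromide can form. The demands are clean monobromination of a very electron-rich ring and halogen–metal exchange faster than attack at silicon.

**8 to 7 to 6, then 6 to 3 and 4.** The O–Si bond of 7 and the side-chain O–CH2OMe bond are protecting-group cuts. The phenol must be masked during metalation, and the chain alcohol must be masked from the exchange step onward. In 6 the aryl–CH2 bond is cut. The carbon between the two acetal oxygens is the most acidic ring position of 3, and 4 delivers the whole chain with its tertiary alcohol in one step. The forward step needs metalation only between the acetals and ring opening of 4 at its CH2–O carbon.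

**3 to 2 to 1.** One O–Si and two O–CH2OMe bonds are cut. This differentiates the three equivalent oxygens of 1 two against one. The cost is a statistical first step on the cheapest material, and the demand is a clean separation.

**18 to 16 and 17.** The bond from ring B to the α-carbon and the bond from the α-carbon to the hydroxymethylene carbon are cut. The formyl carbon of 16 becomes C2, and the diazo carbon of 17 becomes C3 after a 1,2-aryl shift. One step gives the complete three-carbon unit in the enol form the key step needs, instead of a multi-step arylacetate homologation and formylation. The demand is aryl and not hydride migration, under catalytic acid that the acetal and ring D must survive.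

**16 to 15, then 15 to 13 and 14.** The O–CH2OMe bond is cut, then the aryl–CH and O–CMe2 bonds of ring D. 14 supplies all five carbons of ring D. The hydrogen bond between the 2-hydroxyl and the aldehyde in 13 leaves only the 4-oxygen free to close the ring, which gives the angular fusion. The demand is attack at the carbon between the two oxygens of 13.

## Other disconnections considered

Alternative 1: The cut is C3–C4. The precursor A1 is a ring A benzaldehyde whose ortho oxygen carries the CH2–C(=O)–ring B unit. A triazolium-derived carbene would turn the aldehyde into an acyl anion equivalent that adds to the ketone and gives the racemic 3-hydroxyisoflavanone A2. Dehydration across C2–C3 would then give 22.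
- In its favour: the intramolecular aldehyde–ketone benzoin to 3-hydroxychromanones is an established reaction class. On precedent this closure is better supported than the aryne annulation.
- Equal point: ring A needs only ortho-formylation of the symmetric phenol 8, so the regiocontrol is equal, and it needs no silyl triflate.
- Against it here: the aldehyde of A1 is flanked by two oxygen substituents and is strongly deactivated, and the ketone is a hindered ortho-alkoxyaryl ketone. The Breslow intermediate should form and add slowly.
- A stereocentre is made only to be destroyed.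
- Dehydration of the tertiary ketol A2 needs activation in the presence of acid-sensitive groups.
- A1 needs a ring B α-halo ketone, whose preparation competes with the chromene double bond.
- Step economy: one skeletal bond per key step against two, and two steps after the key step against one. The route should be about two steps longer.

Alternative 2: The cut takes ring A apart at C8–C8a, C7–C8, C5–C6 and C4a–C5. Irradiation of the pyranonyl diazo ketone A3 would give a vinylketene by Wolff rearrangement. This would add the siloxyalkyne A4, and on heating the cyclobutenone would open and reclose to the phenol A5 (Danheiser benzannulation).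
- Better points: four bonds form in one step; the alkyne polarity places the chain on C6; the 5-OH is born free and is distinguished from the silylated 7-oxygen; no statistical desymmetrisation of phloroglucinol is needed.
- Equal point: there is no enol geometry question, and regiocontrol is at least as secure as in the chosen plan.
- Against it here: 2H-chromenes open photochemically to ortho-quinone methides under the light needed for the Wolff step.
- The vinylketene can add to the chromene double bond.
- A3 is a hazardous diazo ketone that needs a 5-aryl-4-oxopyran-2-carboxylic acid, itself several steps away.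
- A4 needs its own synthesis.
- Step economy: the key step is richer, but the two precursors cost more steps than 12 and 18, so the route should be longer and less safe.

Alternative 3: The cut is O1–C2, with ring C closed last on a chain in which ring A, C4, C3 and ring B are already joined. Pd(O2CCF3)2 (divalent palladium) under O2 would open the cyclopropanol A6 at the carbinol–CH2 bond. β-Hydride elimination would give the α-methylene ketone, the ring A phenol would add to C2, and dehydrogenation would give A7.
- Better points: the side-chain alcohol can stay free, one protecting group fewer than in 22; the metal is catalytic and O2 is the oxidant.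
- Equal point: the elementary steps have precedent, and the regiocontrol on ring A rests on the same symmetric phenol.
- Against it here: cleavage of the benzylic carbinol–CH(aryl) bond would lead by way of a chalcone to the flavone skeleton.
- Divalent palladium under O2 can attack the chromene double bond in a Wacker-type process and oxidise the electron-rich phenol.
- Two stereocentres are made and destroyed.
- A6 is most directly made from the 2-hydroxydeoxybenzoin, which a one-carbon donor would already close to the isoflavone.
- Step economy: less convergent, and several steps longer than the chosen plan.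

Key step: step 11

Remark on the chemistry: the alkoxy group of the ester is the leaving group of the ring closure and does not appear in the product, so the ethyl ester that ethyl diazoacetate delivers directly is used in place of a methyl ester.

## Route

Step 1
Reactants: 1 phloroglucinol (benzene-1,3,5-triol)
Product: 2 3,5-bis(methoxymethoxy)phenol
Conditions: CH2(OMe)2, AcCl, ZnBr2 (cat.), toluene, rt (MOMCl formed in the flask, 2.0 equiv); then 1, i-Pr2NEt, THF, 0 °C → rt
Reagents that add atoms: chloromethyl methyl ether, COCCl (formed in the flask from dimethoxymethane, COCOC, and acetyl chloride, CC(=O)Cl)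
Why: Williamson-type O-alkylation with an α-chloro ether; the three hydroxyls are equivalent, so the bis-ether is the main member of a statistical mixture and is separated from the mono- and tris-ethers by chromatography. Making the chloro ether in solution avoids handling the neat carcinogen.

Step 2
Reactants: 2 3,5-bis(methoxymethoxy)phenol
Product: 3 [3,5-bis(methoxymethoxy)phenoxy]triisopropylsilane
Conditions: i-Pr3SiCl, imidazole, DMF, rt
Reagents that add atoms: chlorotriisopropylsilane, CC(C)[Si](Cl)(C(C)C)C(C)C
Why: Standard silylation of a phenol; the bulky silyl ether resists n-BuLi and screens its two neighbouring positions, so step 3 should metalate only between the acetals.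

Step 3
Reactants: 3 [3,5-bis(methoxymethoxy)phenoxy]triisopropylsilane; 4 2,2-dimethyloxetane
Product: 6 4-[2,6-bis(methoxymethoxy)-4-(triisopropylsilyloxy)phenyl]-2-methylbutan-2-ol, via aryllithium 5 (not isolated)
Conditions: n-BuLi, THF, 0 °C; then −78 °C, 4, BF3·OEt2; H2O
Reagents that add atoms: none
Why: Directed ortho-metalation at the carbon flanked by two methoxymethoxy groups, then BF3-assisted SN2 opening of the oxetane at its unhindered CH2–O carbon. This should deliver the whole chain with the tertiary alcohol in place.

Step 4
Reactants: 6 4-[2,6-bis(methoxymethoxy)-4-(triisopropylsilyloxy)phenyl]-2-methylbutan-2-ol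
Product: 7 {3,5-bis(methoxymethoxy)-4-[3-(methoxymethoxy)-3-methylbutyl]phenoxy}triisopropylsilane
Conditions: CH2(OMe)2, AcCl, ZnBr2 (cat.), toluene, rt (MOMCl in the flask, 4 equiv); then 6, i-Pr2NEt, n-Bu4NI (cat.), 50 °C
Reagents that add atoms: chloromethyl methyl ether, COCCl (formed in the flask from dimethoxymethane, COCOC, and acetyl chloride, CC(=O)Cl)
Why: Iodide-accelerated acetalisation of the hindered tertiary alcohol. The free alcohol would consume n-BuLi in step 7 and would act as a proton donor and nucleophile in step 11; the silyl ether is not touched.

Step 5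
Reactants: 7 {3,5-bis(methoxymethoxy)-4-[3-(methoxymethoxy)-3-methylbutyl]phenoxy}triisopropylsilane
Product: 8 3,5-bis(methoxymethoxy)-4-[3-(methoxymethoxy)-3-methylbutyl]phenol
Conditions: n-Bu4NF, AcOH, THF, 0 °C
Reagents that add atoms: none
Why: Fluoride cleaves the aryl silyl ether; the acetic acid buffer keeps the electron-rich phenoxide from oxidising, and the acetals are inert.

Step 6
Reactants: 8 3,5-bis(methoxymethoxy)-4-[3-(methoxymethoxy)-3-methylbutyl]phenol
Product: 9 2-bromo-3,5-bis(methoxymethoxy)-4-[3-(methoxymethoxy)-3-methylbutyl]phenol
Conditions: NBS (1.0 equiv), CH2Cl2, −78 → −20 °C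
Reagents that add atoms: N-bromosuccinimide, O=C1CCC(=O)N1Br
Why: Electrophilic aromatic bromination ortho to the free hydroxyl; the two ortho positions are equivalent and the para position is blocked, so only one monobromide can form. One equivalent at low temperature should limit dibromination.

Step 7
Reactants: 9 2-bromo-3,5-bis(methoxymethoxy)-4-[3-(methoxymethoxy)-3-methylbutyl]phenol
Product: 12 3,5-bis(methoxymethoxy)-4-[3-(methoxymethoxy)-3-methylbutyl]-2-(trimethylsilyl)phenyl trifluoromethanesulfonate, via silyl ether 10 (not isolated), via lithium phenoxide 11 (not isolated)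
Conditions: (Me3Si)2NH, THF, 65 °C, then evaporation; n-BuLi, THF, −78 °C; PhNTf2, −78 °C → rt; H2O
Reagents that add atoms: hexamethyldisilazane, C[Si](C)(C)N[Si](C)(C)C; N-phenylbis(trifluoromethanesulfonimide), O=S(=O)(N(c1ccccc1)S(=O)(=O)C(F)(F)F)C(F)(F)F
Why: O-silylation, bromine–lithium exchange and retro-Brook 1,3 shift of silicon from oxygen to carbon put the silyl group where bromine was; the freed phenoxide is triflated in the same flask. The solid triflimide is chosen over Tf2O because it is milder towards the acetals and safer to handle.

Step 8
Reactants: 13 2,4-dihydroxybenzaldehyde; 14 3-methylbut-2-enal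
Product: 15 5-hydroxy-2,2-dimethyl-2H-chromene-6-carbaldehyde
Conditions: Ca(OH)2, MeOH, rt
Reagents that add atoms: none
Why: Knoevenagel-type C-alkylation of the phenoxide at the carbon between the two oxygens, loss of water to an ortho-quinone methide and oxa-6π electrocyclisation. The 2-hydroxyl is tied to the aldehyde by a hydrogen bond, so the 4-oxygen should close the ring and give the angular chromene.

Step 9
Reactants: 15 5-hydroxy-2,2-dimethyl-2H-chromene-6-carbaldehyde
Product: 16 5-(methoxymethoxy)-2,2-dimethyl-2H-chromene-6-carbaldehyde
Conditions: CH2(OMe)2, AcCl, ZnBr2 (cat.), toluene, rt (MOMCl in the flask, 1.5 equiv); then 15, i-Pr2NEt, n-Bu4NI (cat.), 40 °C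
Reagents that add atoms: chloromethyl methyl ether, COCCl (formed in the flask from dimethoxymethane, COCOC, and acetyl chloride, CC(=O)Cl)
Why: O-alkylation of the hydrogen-bonded phenol under iodide catalysis; a free ortho-hydroxyl would cyclise onto the formyl group made in step 10 and would add to the aryne in step 11.

Step 10
Reactants: 16 5-(methoxymethoxy)-2,2-dimethyl-2H-chromene-6-carbaldehyde; 17 ethyl diazoacetate
Product: 18 ethyl (2Z)-3-hydroxy-2-[5-(methoxymethoxy)-2,2-dimethyl-2H-chromen-6-yl]prop-2-enoate
Conditions: HBF4·OEt2 (10 mol %), CH2Cl2, −78 °C, slow addition of 17 (commercial solution)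
Reagents that add atoms: none
Why: Acid-catalysed addition of the diazo ester to the aldehyde and 1,2-aryl shift with loss of N2 give the α-formyl ester, which rests as the hydrogen-bonded Z enol. The 2,4-dioxygenated ring should migrate in preference to hydride, and the catalytic acid at −78 °C should spare the acetal and ring D.

Step 11
Reactants: 12 3,5-bis(methoxymethoxy)-4-[3-(methoxymethoxy)-3-methylbutyl]-2-(trimethylsilyl)phenyl trifluoromethanesulfonate; 18 ethyl (2Z)-3-hydroxy-2-[5-(methoxymethoxy)-2,2-dimethyl-2H-chromen-6-yl]prop-2-enoate
Product: 22 5,7-bis(methoxymethoxy)-6-[3-(methoxymethoxy)-3-methylbutyl]-3-[5-(methoxymethoxy)-2,2-dimethyl-2H-chromen-6-yl]-4H-chromen-4-one, via caesium enolate 19 (not isolated), via aryne 20 (not isolated), via aryl anion 21 (not isolated)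
Conditions: 18, Cs2CO3, THF, rt; then CsF, 12 (1.5 equiv, slow addition), THF, 65 °C
Reagents that add atoms: none
Why: Proposed new method: Cs2CO3 first turns 18 into the chelated caesium enolate 19, so no O–H remains in the flask; fluoride then attacks silicon in 12, and 1,2-loss of triflate gives aryne 20 between C4a and C8a. The enolate oxygen of 19 adds to C8a, the aryne carbon remote from the C5 acetal oxygen, which leaves the charge on C4a (aryl anion 21), where the adjacent C5–O bond stabilises it inductively. 21 attacks the ester held cis to the new aryl ether and ethoxide leaves, so C4–C4a forms after O1–C8a and ring C closes by a 6-exo-trig acyl substitution to the aromatic pyranone. The closest known reaction type is the aryne annulation of salicylate esters to xanthones (O-arylation, then intramolecular acyl substitution); here the phenoxide is replaced by the enolate oxygen of an α-formyl ester, which has not been shown. No stereocentre is formed. Three selectivities are needed: addition at C8a and not C4a, secured by the inductive and steric bias of the 3-alkoxyaryne; O- and not C-arylation, favoured because the carbon terminus of 19 is fully substituted and screened by ring B with its ortho acetal; and an enol ether with oxygen cis to the ester, favoured by the U-shaped chelate that caesium forms with both oxygens in THF without crown ether or polar co-solvent. The protected side chain, the preformed enolate and THF in place of acetonitrile keep proton donors away from 21, and the mildly basic medium should leave the chromene and the acetals untouched.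

Step 12
Reactants: 22 5,7-bis(methoxymethoxy)-6-[3-(methoxymethoxy)-3-methylbutyl]-3-[5-(methoxymethoxy)-2,2-dimethyl-2H-chromen-6-yl]-4H-chromen-4-one
Product: 23 Kanzonol T, 5,7-dihydroxy-6-(3-hydroxy-3-methylbutyl)-3-(5-hydroxy-2,2-dimethyl-2H-chromen-6-yl)-4H-chromen-4-one
Conditions: 2 M aq. HCl, MeOH–THF, 40 °C
Reagents that add atoms: none
Why: Acid-catalysed acetal exchange with methanol removes all four methoxymethyl groups. The tertiary alkyl acetal is the most basic and should leave at least as fast as the aryl ones, so dilute acid at or below 40 °C should suffice, conditions under which the tertiary alcohol should not ionise and the chromene should not be hydrated.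

## Compound list

1 | phloroglucinol (benzene-1,3,5-triol) | Oc1cc(O)cc(O)c1 | starting material
2 | 3,5-bis(methoxymethoxy)phenol | COCOc1cc(O)cc(OCOC)c1 | intermediate
3 | [3,5-bis(methoxymethoxy)phenoxy]triisopropylsilane | COCOc1cc(OCOC)cc(O[Si](C(C)C)(C(C)C)C(C)C)c1 | intermediate
4 | 2,2-dimethyloxetane | CC1(C)CCO1 | starting material
5 | [2,6-bis(methoxymethoxy)-4-(triisopropylsilyloxy)phenyl]lithium | [Li]c1c(OCOC)cc(O[Si](C(C)C)(C(C)C)C(C)C)cc1OCOC | intermediate (not isolated)
6 | 4-[2,6-bis(methoxymethoxy)-4-(triisopropylsilyloxy)phenyl]-2-methylbutan-2-ol | CC(C)(O)CCc1c(OCOC)cc(O[Si](C(C)C)(C(C)C)C(C)C)cc1OCOC | intermediate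
7 | {3,5-bis(methoxymethoxy)-4-[3-(methoxymethoxy)-3-methylbutyl]phenoxy}triisopropylsilane | COCOC(C)(C)CCc1c(OCOC)cc(O[Si](C(C)C)(C(C)C)C(C)C)cc1OCOC | intermediate
8 | 3,5-bis(methoxymethoxy)-4-[3-(methoxymethoxy)-3-methylbutyl]phenol | COCOC(C)(C)CCc1c(OCOC)cc(O)cc1OCOC | intermediate
9 | 2-bromo-3,5-bis(methoxymethoxy)-4-[3-(methoxymethoxy)-3-methylbutyl]phenol | COCOC(C)(C)CCc1c(OCOC)cc(O)c(Br)c1OCOC | intermediate
10 | {2-bromo-3,5-bis(methoxymethoxy)-4-[3-(methoxymethoxy)-3-methylbutyl]phenoxy}trimethylsilane | COCOC(C)(C)CCc1c(OCOC)cc(O[Si](C)(C)C)c(Br)c1OCOC | intermediate (not isolated)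
11 | lithium 3,5-bis(methoxymethoxy)-4-[3-(methoxymethoxy)-3-methylbutyl]-2-(trimethylsilyl)phenoxide | COCOC(C)(C)CCc1c(OCOC)cc([O-])c([Si](C)(C)C)c1OCOC.[Li+] | intermediate (not isolated)
12 | 3,5-bis(methoxymethoxy)-4-[3-(methoxymethoxy)-3-methylbutyl]-2-(trimethylsilyl)phenyl trifluoromethanesulfonate | C[Si](C)(C)c1c(OS(=O)(=O)C(F)(F)F)cc(OCOC)c(CCC(C)(C)OCOC)c1OCOC | intermediate
13 | 2,4-dihydroxybenzaldehyde | O=Cc1ccc(O)cc1O | starting material
14 | 3-methylbut-2-enal | CC(C)=CC=O | starting material
15 | 5-hydroxy-2,2-dimethyl-2H-chromene-6-carbaldehyde | O=Cc1ccc2c(c1O)C=CC(C)(C)O2 | intermediate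
16 | 5-(methoxymethoxy)-2,2-dimethyl-2H-chromene-6-carbaldehyde | O=Cc1ccc2c(c1OCOC)C=CC(C)(C)O2 | intermediate
17 | ethyl diazoacetate | CCOC(=O)C=[N+]=[N-] | starting material
18 | ethyl (2Z)-3-hydroxy-2-[5-(methoxymethoxy)-2,2-dimethyl-2H-chromen-6-yl]prop-2-enoate | CCOC(=O)/C(=C\O)c1ccc2c(c1OCOC)C=CC(C)(C)O2 | intermediate
19 | caesium (1Z)-3-ethoxy-2-[5-(methoxymethoxy)-2,2-dimethyl-2H-chromen-6-yl]-3-oxoprop-1-en-1-olate | CCOC(=O)/C(=C\[O-])c1ccc2c(c1OCOC)C=CC(C)(C)O2.[Cs+] | intermediate (not isolated)
20 | 3,5-bis(methoxymethoxy)-4-[3-(methoxymethoxy)-3-methylbutyl]-1,2-didehydrobenzene (the ring A aryne) | COCOC1=C(CCC(C)(C)OCOC)C(OCOC)=CC#C1 | intermediate (not isolated)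
21 | caesium 2-{[(1Z)-3-ethoxy-2-[5-(methoxymethoxy)-2,2-dimethyl-2H-chromen-6-yl]-3-oxoprop-1-en-1-yl]oxy}-4,6-bis(methoxymethoxy)-5-[3-(methoxymethoxy)-3-methylbutyl]benzen-1-ide | CCOC(=O)/C(=C\Oc1cc(OCOC)c(CCC(C)(C)OCOC)c(OCOC)[c-]1)c1ccc2c(c1OCOC)C=CC(C)(C)O2.[Cs+] | intermediate (not isolated)
22 | 5,7-bis(methoxymethoxy)-6-[3-(methoxymethoxy)-3-methylbutyl]-3-[5-(methoxymethoxy)-2,2-dimethyl-2H-chromen-6-yl]-4H-chromen-4-one | CC(C)(OCOC)CCc1c(OCOC)cc2occ(-c3ccc4c(c3OCOC)C=CC(C)(C)O4)c(=O)c2c1OCOC | intermediate
23 | Kanzonol T, 5,7-dihydroxy-6-(3-hydroxy-3-methylbutyl)-3-(5-hydroxy-2,2-dimethyl-2H-chromen-6-yl)-4H-chromen-4-one | CC(C)(O)CCc1c(O)cc2occ(-c3ccc4c(c3O)C=CC(C)(C)O4)c(=O)c2c1O | target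

## Step count and least certain steps

Total step count: 12. Longest linear sequence: 9 (steps 1 to 7, then 11 and 12); the ring B branch has 3 steps (8 to 10).

**Step 11 (the step labelled as a proposed new method).** Three processes are most likely to divert it.
- C-arylation of the enolate, followed by transfer of the formyl group to the aryl anion. This is the usual course of β-dicarbonyl enolates with arynes, and only the crowding at the α-carbon opposes it.
- O-arylation through the open rotamer of the enolate, which puts the aryl anion trans to the ester, where it can only be protonated. Simple O-alkylation of such enolates in polar media is known to favour that geometry.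
- Protonation of 21 before acyl capture.

Fallback with known chemistry, setting out from 18 and 9 and returning at 22: the same two bonds are made in the same order, but the aryl anion comes from halogen–metal exchange. Chelation-controlled enol sulfonylation of 18 (TsCl, TMEDA, LiCl, MeCN, 0 °C) should give the Z enol tosylate F1. Addition–elimination of the phenoxide of 9 (K3PO4, DMF, rt), with retention, should give the Z 3-(2-bromoaryloxy)acrylate F2. t-BuLi (2 equiv, THF, −100 °C) should then form the aryllithium F3, which closes onto the cis ester in a Parham cyclisation to 22.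

**Step 10.** The catalytic acid may strip the ortho methoxymethyl group (the freed phenol would then close onto the formyl group) or start oligomerisation of the chromene. Hydride instead of aryl migration would give the β-keto ester. Fallback from 16, returning at 18:
- CHCl3 and DBU should give the racemic trichloromethyl carbinol F4.
- Jocic-type reductive homologation (NaBH4, NaOH, t-BuOH, 55 °C) should give the arylacetic acid F5.
- EtI and K2CO3 in DMF should give the ethyl arylacetate F6.
- Claisen formylation (NaH, HCO2Et, THF, then AcOH) should give 18.

**Step 3.** BF3 may ionise the oxetane at its tertiary carbon (ring opening to an unsaturated alcohol or oligomers) faster than the hindered aryllithium attacks the CH2 carbon, or proton transfer may return 3. Fallback from 3 (through 5), returning at 6: alkylation of 5 with prenyl bromide (CuBr·SMe2, THF, −78 → 0 °C) should give the prenyl arene F7. Mukaiyama hydration (Co(acac)2 cat., PhSiH3, O2, i-PrOH) should then add water in the Markovnikov sense to give 6.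

**Step 12.** If the side-chain acetal lags behind the aryl acetals, stronger acid or heat would be needed. The tertiary C–O bond could then ionise, with closure onto the 5- or 7-oxygen or loss of water, and the chromene could be hydrated. Fallback from 22, returning at 23, as a staged and chemoselective end game: NaHSO4·SiO2 (CH2Cl2, rt) should cleave only the three phenolic acetals and give the triphenol with the side-chain acetal intact, F8. Aprotic transfer of the last methoxymethyl group to sulfur (ZnBr2, n-PrSH, CH2Cl2, 0 °C) should then free the tertiary alcohol without protonating it.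

## Further compounds

F1 | step 11 | ethyl (2Z)-2-[5-(methoxymethoxy)-2,2-dimethyl-2H-chromen-6-yl]-3-(tosyloxy)prop-2-enoate | CCOC(=O)/C(=C\OS(=O)(=O)c1ccc(C)cc1)c1ccc2c(c1OCOC)C=CC(C)(C)O2
F2 | step 11 | ethyl (2Z)-3-{2-bromo-3,5-bis(methoxymethoxy)-4-[3-(methoxymethoxy)-3-methylbutyl]phenoxy}-2-[5-(methoxymethoxy)-2,2-dimethyl-2H-chromen-6-yl]prop-2-enoate | CCOC(=O)/C(=C\Oc1cc(OCOC)c(CCC(C)(C)OCOC)c(OCOC)c1Br)c1ccc2c(c1OCOC)C=CC(C)(C)O2
F3 | step 11 | the aryllithium formed from F2 by bromine–lithium exchange | CCOC(=O)/C(=C\Oc1cc(OCOC)c(CCC(C)(C)OCOC)c(OCOC)c1[Li])c1ccc2c(c1OCOC)C=CC(C)(C)O2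
F4 | step 10 | 2,2,2-trichloro-1-[5-(methoxymethoxy)-2,2-dimethyl-2H-chromen-6-yl]ethan-1-ol (racemic) | OC(c1ccc2c(c1OCOC)C=CC(C)(C)O2)C(Cl)(Cl)Cl
F5 | step 10 | [5-(methoxymethoxy)-2,2-dimethyl-2H-chromen-6-yl]acetic acid | OC(=O)Cc1ccc2c(c1OCOC)C=CC(C)(C)O2
F6 | step 10 | ethyl [5-(methoxymethoxy)-2,2-dimethyl-2H-chromen-6-yl]acetate | CCOC(=O)Cc1ccc2c(c1OCOC)C=CC(C)(C)O2
F7 | step 3 | [3,5-bis(methoxymethoxy)-4-(3-methylbut-2-en-1-yl)phenoxy]triisopropylsilane | CC(C)=CCc1c(OCOC)cc(O[Si](C(C)C)(C(C)C)C(C)C)cc1OCOC
F8 | step 12 | 5,7-dihydroxy-3-(5-hydroxy-2,2-dimethyl-2H-chromen-6-yl)-6-[3-(methoxymethoxy)-3-methylbutyl]-4H-chromen-4-one | CC(C)(OCOC)CCc1c(O)cc2occ(-c3ccc4c(c3O)C=CC(C)(C)O4)c(=O)c2c1O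
A1 | alternative 1 | 2-{2-[5-(methoxymethoxy)-2,2-dimethyl-2H-chromen-6-yl]-2-oxoethoxy}-4,6-bis(methoxymethoxy)-5-[3-(methoxymethoxy)-3-methylbutyl]benzaldehyde | O=Cc1c(OCOC)c(CCC(C)(C)OCOC)c(OCOC)cc1OCC(=O)c1ccc2c(c1OCOC)C=CC(C)(C)O2
A2 | alternative 1 | 3-hydroxy-5,7-bis(methoxymethoxy)-6-[3-(methoxymethoxy)-3-methylbutyl]-3-[5-(methoxymethoxy)-2,2-dimethyl-2H-chromen-6-yl]chroman-4-one (racemic) | O=C1c2c(OCOC)c(CCC(C)(C)OCOC)c(OCOC)cc2OCC1(O)c1ccc2c(c1OCOC)C=CC(C)(C)O2
A3 | alternative 2 | 2-diazo-1-{5-[5-(methoxymethoxy)-2,2-dimethyl-2H-chromen-6-yl]-4-oxo-4H-pyran-2-yl}ethan-1-one | [N-]=[N+]=CC(=O)c1cc(=O)c(-c2ccc3c(c2OCOC)C=CC(C)(C)O3)co1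
A4 | alternative 2 | triisopropyl{[5-(methoxymethoxy)-5-methylhex-1-yn-1-yl]oxy}silane | CC(C)(OCOC)CCC#CO[Si](C(C)C)(C(C)C)C(C)C
A5 | alternative 2 | 5-hydroxy-6-[3-(methoxymethoxy)-3-methylbutyl]-3-[5-(methoxymethoxy)-2,2-dimethyl-2H-chromen-6-yl]-7-(triisopropylsilyloxy)-4H-chromen-4-one | CC(C)(OCOC)CCc1c(O[Si](C(C)C)(C(C)C)C(C)C)cc2occ(-c3ccc4c(c3OCOC)C=CC(C)(C)O4)c(=O)c2c1O
A6 | alternative 3 | 1-[2-hydroxy-5-(3-hydroxy-3-methylbutyl)-4,6-bis(methoxymethoxy)phenyl]-2-[5-(methoxymethoxy)-2,2-dimethyl-2H-chromen-6-yl]cyclopropan-1-ol (racemic, mixture of cis and trans isomers) | CC(C)(O)CCc1c(OCOC)cc(O)c(C2(O)CC2c2ccc3c(c2OCOC)C=CC(C)(C)O3)c1OCOC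
A7 | alternative 3 | 6-(3-hydroxy-3-methylbutyl)-5,7-bis(methoxymethoxy)-3-[5-(methoxymethoxy)-2,2-dimethyl-2H-chromen-6-yl]-4H-chromen-4-one | CC(C)(O)CCc1c(OCOC)cc2occ(-c3ccc4c(c3OCOC)C=CC(C)(C)O4)c(=O)c2c1OCOC
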